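**Retrosynthetic overview**

- The strategy rests on the substitution pattern of the pyrrole ring: C4 and C5 are unsubstituted CH positions, C3 carries only the nonadecyl chain, and C2 carries the ester next to N1. The C3=C4 bond can therefore be traced back to an N-allyl group (N1–C5–C4) and a 1-alkylvinyl group on a glycine α-carbon (C2–C3).
- Target 14 comes from the N-tosyl 2,5-dihydropyrrole 12 by loss of p-toluenesulfinate and tautomerisation.
- The only ring is formed by ring-closing metathesis of diene 11, which makes C3=C4.
- Diene 11 comes from N-allylation of sulfonamide 9, itself made by adding alkenyl Grignard reagent 8 to the N-tosyl imine 7 of methyl glyoxylate.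
- Reagent 8 comes from 2-bromohenicos-1-ene 4 (octadecyl Grignard reagent plus 2,3-dibromopropene); imine 7 comes from methyl glyoxylate and tosyl isocyanate.

Key step: step 5

Remark: C2 of compounds 9, 11 and 12 is a stereocentre carried as the racemate; it is erased on aromatisation, and the target is achiral.

**Route**

Step 1
Reactants: 1 1-bromooctadecane; 2 2,3-dibromopropene
Product: 4 2-bromohenicos-1-ene, via octadecylmagnesium bromide 3 (not isolated)
Conditions: Mg, THF, 50 °C; then 2 (1.2 equiv), CuBr·SMe2 (5 mol %), THF, 0 °C to rt
Reagents that add atoms: none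
Why: The Grignard reagent displaces the allylic bromide of 2 in a copper-catalysed Grignard–allyl halide coupling (SN2 and SN2' paths give the same product) while the vinylic C–Br bond stays intact.

Step 2
Reactants: 5 methyl glyoxylate (freshly distilled monomer); 6 p-toluenesulfonyl isocyanate
Product: 7 methyl (E)-2-(tosylimino)acetate
Conditions: toluene, reflux, N2; solvent removed, imine used crude
Reagents that add atoms: none
Why: The aldehyde carbonyl exchanges with the N=C=O group of the sulfonyl isocyanate with loss of CO2 (aza-Wittig-like carbonyl–isocyanate exchange), the standard preparation of N-sulfonyl iminoacetates.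

Step 3
Reactants: 4 2-bromohenicos-1-ene; 7 methyl (E)-2-(tosylimino)acetate
Product: 9 methyl 3-methylidene-2-(tosylamino)docosanoate (racemic), via henicos-1-en-2-ylmagnesium bromide 8 (not isolated)
Conditions: Mg (I2 cat.), THF, 45 °C; cooled and added to 7 (1.2 equiv) in THF, −78 °C; 1 M aq HCl quench
Reagents that add atoms: none
Why: Magnesium inserts into the vinylic C–Br bond and the alkenyl Grignard reagent adds to the strongly electrophilic N-sulfonyl imine carbon faster than to the ester at −78 °C (Grignard addition to an α-imino ester, a known entry to β,γ-unsaturated α-amino esters); the new C2 centre forms as the racemate, which is immaterial because step 6 destroys it.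

Step 4
Reactants: 9 methyl 3-methylidene-2-(tosylamino)docosanoate; 10 allyl bromide
Product: 11 methyl 2-[allyl(tosyl)amino]-3-methylidenedocosanoate (racemic)
Conditions: K2CO3, DMF, 0 °C to rt
Reagents that add atoms: none
Why: The sulfonamide N–H is far more acidic than the C2–H, so carbonate should generate only the nitrogen anion, which is alkylated by allyl bromide (SN2 N-alkylation of a sulfonamide) without moving the β,γ-alkene.

Step 5
Reactants: 11 methyl 2-[allyl(tosyl)amino]-3-methylidenedocosanoate
Product: 12 methyl 3-nonadecyl-1-tosyl-2,5-dihydro-1H-pyrrole-2-carboxylate (racemic)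
Conditions: second-generation Grubbs catalyst RuCl2(=CHPh)(PCy3)(H2IMes) (5 mol %), 1,4-benzoquinone (10 mol %), degassed CH2Cl2 (0.01 M), 40 °C
Reagents that add atoms: none
Why: The ruthenium benzylidene exchanges onto the unhindered N-allyl terminus, and the resulting N–CH2–CH=[Ru] alkylidene adds across the C3 methylidene alkene to a ruthenacyclobutane whose cycloreversion forms C3=C4 and a Ru=CH2 carrier that leaves as ethene in the next turnover. The closest known reaction type is ring-closing olefin metathesis of N-sulfonyl N-allyl allylic amine dienes to 3-pyrrolines, which accepts 1,1-disubstituted partners and gives trisubstituted ring alkenes. The 2,5-dihydro-1H-pyrrole ring (N1–C2–C3=C4–C5) is closed by this intramolecular [2+2] cycloaddition and cycloreversion between the allyl CH (C4) and C3, a five-membered closure driven by loss of volatile ethene. No new stereocentre is created, and the racemic C2 centre is carried through unchanged. The step needs ring closure to outrun double-bond migration in the β,γ-unsaturated ester or the N-allyl group and intermolecular metathesis; high dilution, the favoured five-membered ring, the non-coordinating sulfonamide nitrogen, benzoquinone as a scavenger of ruthenium hydrides and the reluctance of the hindered 1,1-disubstituted alkene to homodimerise should secure this.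

Step 6
Reactants: 12 methyl 3-nonadecyl-1-tosyl-2,5-dihydro-1H-pyrrole-2-carboxylate
Product: 14 methyl 3-nonadecyl-1H-pyrrole-2-carboxylate (target), via methyl 4-nonadecyl-2H-pyrrole-5-carboxylate 13 (not isolated)
Conditions: DBU (3 equiv), toluene, 80 °C
Reagents that add atoms: none
Why: DBU removes the acidic allylic C2–H next to the ester, the carbanion expels p-toluenesulfinate from nitrogen (E1cB elimination) to give 2H-pyrrole 13, and a base-mediated proton shift from C5 to nitrogen aromatises it to the 1H-pyrrole.

**Compound list**

1 | 1-bromooctadecane | CCCCCCCCCCCCCCCCCCBr | starting material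
2 | 2,3-dibromopropene | C=C(Br)CBr | starting material
3 | octadecylmagnesium bromide | CCCCCCCCCCCCCCCCCC[Mg]Br | intermediate (not isolated)
4 | 2-bromohenicos-1-ene | CCCCCCCCCCCCCCCCCCCC(Br)=C | intermediate
5 | methyl glyoxylate | COC(=O)C=O | starting material
6 | p-toluenesulfonyl isocyanate | Cc1ccc(cc1)S(=O)(=O)N=C=O | starting material
7 | methyl (E)-2-(tosylimino)acetate | COC(=O)/C=N/S(=O)(=O)c1ccc(C)cc1 | intermediate
8 | henicos-1-en-2-ylmagnesium bromide | CCCCCCCCCCCCCCCCCCCC(=C)[Mg]Br | intermediate (not isolated)
9 | methyl 3-methylidene-2-(tosylamino)docosanoate (racemic) | CCCCCCCCCCCCCCCCCCCC(=C)C(NS(=O)(=O)c1ccc(C)cc1)C(=O)OC | intermediate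
10 | allyl bromide | C=CCBr | starting material
11 | methyl 2-[allyl(tosyl)amino]-3-methylidenedocosanoate (racemic) | CCCCCCCCCCCCCCCCCCCC(=C)C(N(CC=C)S(=O)(=O)c1ccc(C)cc1)C(=O)OC | intermediate
12 | methyl 3-nonadecyl-1-tosyl-2,5-dihydro-1H-pyrrole-2-carboxylate (racemic) | CCCCCCCCCCCCCCCCCCCC1=CCN(S(=O)(=O)c2ccc(C)cc2)C1C(=O)OC | intermediate
13 | methyl 4-nonadecyl-2H-pyrrole-5-carboxylate | CCCCCCCCCCCCCCCCCCCC1=CCN=C1C(=O)OC | intermediate (not isolated)
14 | methyl 3-nonadecyl-1H-pyrrole-2-carboxylate | CCCCCCCCCCCCCCCCCCCc1cc[nH]c1C(=O)OC | target

**Step count**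

Total step count: 6. Longest linear sequence: 5 steps (steps 1, 3, 4, 5, 6); step 2 is a one-step side branch.

**Steps most likely to fail**

Step 3. The Grignard reagent may attack the ester or the imine nitrogen instead of the imine carbon, and the moisture-sensitive imine may hydrolyse or oligomerise before it is consumed. The fallback sets out from 4 (through Grignard reagent 8) and returns to the route at diene 11, bypassing 7, 9 and step 4. Reagent 8 would be quenched with B(OMe)3 at −78 °C and hydrolysed with 1 M HCl to henicos-1-en-2-ylboronic acid F1. A Petasis borono-Mannich reaction of F1 with glyoxylic acid monohydrate and allylamine (CH2Cl2/hexafluoroisopropanol, rt) should give 2-(allylamino)-3-methylidenedocosanoic acid F2. In that reaction the alkenyl group is transferred within a boronate–iminium complex, so no ester or sulfonyl imine is exposed to a basic organometallic. Fischer esterification (HCl in MeOH, reflux, NaHCO3 work-up) to methyl 2-(allylamino)-3-methylidenedocosanoate F3, followed by N-sulfonylation (TsCl, pyridine, DMAP, CH2Cl2), would deliver 11.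

Step 5. Ruthenium hydride species may move either double bond, or intermolecular metathesis may compete, if closure onto the hindered 1,1-disubstituted alkene is slow. The fallback sets out from 9 (step 4 is then not needed) and returns at target 14; it builds the ring without metathesis, with the methylidene carbon becoming C4 and carbon monoxide supplying C5. Rhodium-catalysed hydroformylation of 9 [Rh(acac)(CO)2, tris(2,4-di-tert-butylphenyl) phosphite, CO and H2 at 20 bar each, toluene, 80 °C] should place the formyl group on the terminal carbon to give methyl 3-(2-oxoethyl)-2-(tosylamino)docosanoate F4. This aldehyde should close with the sulfonamide N–H to methyl 5-hydroxy-3-nonadecyl-1-tosylpyrrolidine-2-carboxylate F5 (mixture of diastereomers). Acid-catalysed dehydration (pyridinium p-toluenesulfonate, toluene, 80 °C) should give the cyclic enamide methyl 3-nonadecyl-1-tosyl-2,3-dihydro-1H-pyrrole-2-carboxylate F6. DBU in hot toluene, as in step 6, should then eliminate sulfinate to methyl 3-nonadecyl-3H-pyrrole-2-carboxylate F7, which tautomerises to 14.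

Step 4. Deprotonation at C2 of the product under the basic conditions may move the β,γ-double bond into conjugation with the ester. The fallback sets out from 9 and returns at 11 without new intermediates. A Mitsunobu N-alkylation with allyl alcohol (PPh3, diisopropyl azodicarboxylate, THF, 0 °C to rt) activates the alcohol instead of using an external base, so the only anion present is the sulfonamide nitrogen paired with the alkoxyphosphonium ion.

**Further compounds**

F1 | step 3 | henicos-1-en-2-ylboronic acid | CCCCCCCCCCCCCCCCCCCC(=C)B(O)O
F2 | step 3 | 2-(allylamino)-3-methylidenedocosanoic acid (racemic) | CCCCCCCCCCCCCCCCCCCC(=C)C(NCC=C)C(=O)O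
F3 | step 3 | methyl 2-(allylamino)-3-methylidenedocosanoate (racemic) | CCCCCCCCCCCCCCCCCCCC(=C)C(NCC=C)C(=O)OC
F4 | step 5 | methyl 3-(2-oxoethyl)-2-(tosylamino)docosanoate (mixture of diastereomers) | CCCCCCCCCCCCCCCCCCCC(CC=O)C(NS(=O)(=O)c1ccc(C)cc1)C(=O)OC
F5 | step 5 | methyl 5-hydroxy-3-nonadecyl-1-tosylpyrrolidine-2-carboxylate (mixture of diastereomers) | CCCCCCCCCCCCCCCCCCCC1CC(O)N(S(=O)(=O)c2ccc(C)cc2)C1C(=O)OC
F6 | step 5 | methyl 3-nonadecyl-1-tosyl-2,3-dihydro-1H-pyrrole-2-carboxylate (mixture of diastereomers) | CCCCCCCCCCCCCCCCCCCC1C=CN(S(=O)(=O)c2ccc(C)cc2)C1C(=O)OC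
F7 | step 5 | methyl 3-nonadecyl-3H-pyrrole-2-carboxylate | CCCCCCCCCCCCCCCCCCCC1C=CN=C1C(=O)OC
F0 | step 4 | none | none
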